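None of the readings can show the first chain carrier, yet its fate can be counted from them. Among the candidate steps, partner turns it into target and transfer agent turns it into side product, so the products should grow as the rates of those two steps.

| setting | spring | dawn | midnight | flask |
|---|---|---|---|---|
| substrate | 20 mM | 20 mM | 20 mM | 20 mM |
| partner | 1.3 equiv | 1.3 equiv | 2.6 equiv | 1.30 equiv |
| transfer agent | 1 mM | 4 mM | 2 mM | 2.00 mM |
| protic impurity | 10 mM | 10 mM | 10 mM | 10.0 mM |
| scavenger | 0.50 equiv | 0.50 equiv | 0.50 equiv | 0.500 equiv |
| initiator | 5 mol% | 5 mol% | 5 mol% | 5 mol% |
| remark | run made earlier | run made earlier | run made earlier |  |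
| time |  |  |  | 2.5 h |

| run | time / h | target / % | side product / % |
|---|---|---|---|
| spring | 0.417 | 1.3 | 1.0 |
| spring | 0.833 | 2.9 | 1.4 |
| spring | 1.33 | 3.4 | 2.1 |
| spring | 1.50 | 4.1 | 1.8 |
| spring | 2.00 | 5.2 | 2.9 |
| spring | 2.50 | 6.6 | 3.6 |
| spring | 3.00 | 8.8 | 4.0 |
| dawn | 0.417 | 0.5 | 0.5 |
| dawn | 0.833 | 0.4 | 0.9 |
| dawn | 1.33 | 1.3 | 1.9 |
| dawn | 1.50 | 1.2 | 2.2 |
| dawn | 2.00 | 1.0 | 3.0 |
| dawn | 2.50 | 1.6 | 3.7 |
| dawn | 3.00 | 1.5 | 4.4 |
| midnight | 0.250 | 0.9 | 0.4 |
| midnight | 0.417 | 1.2 | 0.6 |
| midnight | 0.833 | 2.6 | 1.8 |
| midnight | 1.50 | 4.2 | 2.1 |
| midnight | 3.00 | 5.8 | 4.0 |

(readings scatter by 0.3 percentage points)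

- a species is counted by the substrate in it: one ended chains B counts as two
- amounts and yields of released group count idle adduct too
- candidate steps: initiator -> 2 initiating radical; substrate + initiating radical -> capped initiator + first chain carrier; partner + first chain carrier -> target + second chain carrier; substrate + second chain carrier -> released group + first chain carrier; transfer agent + first chain carrier -> side product + idle radical; 2 idle radical -> ended radicals; 2 second chain carrier -> ended chains A; 2 first chain carrier -> ended chains B; partner -> decomposed reagent; partner + protic impurity -> quenched reagent; partner + released group <-> idle adduct; scavenger + released group -> scavenged by-product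

1. concentration of target at 2.5 h, in mM
2. concentration of side product at 2.5 h, in mM

Up to 0.833 h the spring run reads target over side product as 1.75. Dividing by the charged c(partner)/c(transfer agent) leaves a selectivity factor of 0.0673, a reading with its scatter. Multiplying it by this flask's charged c(partner)/c(transfer agent) gives 0.875 as the branching number G, the target made per side product made at the charged amounts. At G equal to one the first chain carrier goes equally to partner and transfer agent, and by this reading the flask starts just below that crossing.

The midnight run tests this: G there is 1.75, and its readings up to 0.833 h give 1.68. One number is still not enough, since the midnight ratio reads lower, 1.45, by 3.00 h, a factor of 0.864 that carries the scatter of the readings. This reckoning takes that factor over as an estimate, midnight having this flask's transfer agent charge but more partner.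

Side product reads 3.6% in spring and 3.7% in dawn at 2.50 h, and the transfer agent charges of these runs lie on either side of this flask's, so their mean gives an estimate of 0.730 mM. This reckoning then gives 0.552 mM of target.

The forecast gave 0.58 mM (0.43 mM to 0.74 mM) of target, which is more than this reckoning, and 0.7 mM (0.62 mM to 0.78 mM) of side product, which is less, holding that “the radical flux is initiation-limited”.

The flask gives 0.542 mM of target and 0.701 mM of side product, inside both forecast ranges.

    initiator → 2 initiating radical (k = 0.00289 /min)
    substrate + initiating radical → capped initiator + first chain carrier (k = 1.75 × 10⁵ /M/s)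
    partner + first chain carrier → target + second chain carrier (k = 1.37 × 10⁵ /M/min)
    substrate + second chain carrier → released group + first chain carrier (k = 76400 /M/min)
    transfer agent + first chain carrier → side product + idle radical (kL = 32800 /M/s)
    2 idle radical → ended radicals (k = 1.00 × 10⁷ /M/s)
    2 second chain carrier → ended chains A (k = 2.00 × 10⁷ /M/s)
    2 first chain carrier → ended chains B (k = 7.00 × 10⁶ /M/s)
    partner → decomposed reagent (k = 0.00332 /min)
    partner + protic impurity → quenched reagent (k = 0.204 /M/min)
    partner + released group ⇌ idle adduct, settled at all times (K = 30.9 /M)
    scavenger + released group → scavenged by-product (k = 53.9 /M/min)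

Up to 2.5 h the flask turned over 2.70% of its substrate through the step with second chain carrier, less than the 3.52% through the initiating step, which makes 0.767 chain turns per start. With 0.80 mM of transfer agent, the neighbour has G of 2.19, above the crossing, which on the same side product and undamped gives 1.60 mM of target. The computed neighbour holds 2.01 mM of target and 0.666 mM of side product, with 17% of its transfer agent left.

Readings and results were generated by integration with made-up constants, and the scatter is random.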